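**Retrosynthetic overview**
- The target is the isovalerate of a trans α-ketol. The ester comes from Mitsunobu inversion of the cis ketol, and the cis ketol comes from a ring-expanding α-ketol (acyloin) 1,2-shift of a 1-hydroxycyclopentane-1-carbaldehyde (5 → 6 ring).
- The ring oxirane is installed on the cyclopentene before expansion by OH-directed epoxidation from the tertiary carbinol, which places it cis to the side chain. The formyl carbon comes from a vinyl group by ozonolysis.
- The dienone side chain comes from opening a spiro-epoxy γ-lactone with an (E)-alkenyllithium made from 2-methylbut-3-yn-2-ol. The lactone forms by vinyl-Grignard addition to a cyclopentenone glycidic ester.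
- The glycidic ester, with both side-chain stereocentres, comes from a catalytic asymmetric Mukaiyama aldol/Darzens closure between the silyl dienol ether of 2-methylcyclopent-2-enone and methyl bromopyruvate.
- Ring order: side-chain oxirane → temporary γ-lactone → ring oxirane → cyclopentane to cyclohexanone.

Assumption: locants C1–C14 refer to the target (ring C1 = CH–O-ester, C2 = C=O, C3 = C–Me, C4, C5, C6 = CH–side chain; C7 = oxirane C, C8 = C=O, C9=C10, C11 = C–OH, C14 = oxirane CH2); LDA, vinylmagnesium bromide, n-BuLi and LiOt-Bu are bought as solutions.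

**Step 1**
Reactants: 1 2-methylcyclopent-2-en-1-one
Product: 2 trimethyl[(5-methylcyclopenta-1,4-dien-1-yl)oxy]silane
Conditions: LDA (1.05 equiv), THF, −78 °C; TMSCl, −78 → 0 °C; pentane, filtration, used at once
Reagents that add atoms: chlorotrimethylsilane, C[Si](C)(C)Cl
Why: Kinetic α′-deprotonation of the enone by LDA and O-silylation (silyl enol ether formation) gives the cross-conjugated 2-silyloxydiene, whose only nucleophilic carbon is the future C6; no stereocentre is formed.

**Step 2**
Reactants: 2 trimethyl[(5-methylcyclopenta-1,4-dien-1-yl)oxy]silane; 3 methyl 3-bromo-2-oxopropanoate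
Product: 5 methyl (2R)-2-[(1S)-3-methyl-2-oxocyclopent-3-en-1-yl]oxirane-2-carboxylate, via silylated bromohydrin aldol adduct 4 (not isolated)
Conditions: [Cu((S,S)-t-Bu-box)](OTf)2 (10 mol%), THF, −78 °C; then TBAF (1.1 equiv), −78 → −20 °C
Reagents that add atoms: none
Why: Proposed new method: a catalytic enantioselective Mukaiyama aldol/Darzens annulation in which the bromopyruvate binds Cu(II) as a five-membered keto-ester chelate, the enolsilane attacks the unshielded ketone face (the face attacked in pyruvate itself) through an open transition state with syn (like) topicity, and fluoride then frees the tertiary alkoxide, which displaces the primary bromide 3-exo-tet; this forms the C6–C7 bond, the oxirane and both stereocentres (C6, C7), and the closest known reaction is the Cu(II)–box-catalysed aldol addition of enolsilanes to pyruvate esters followed by a classical halohydrin closure, which has not been shown with a bromopyruvate or with a cyclic cross-conjugated dienoxysilane.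

**Step 3**
Reactants: 5 methyl (2R)-2-[(1S)-3-methyl-2-oxocyclopent-3-en-1-yl]oxirane-2-carboxylate; 6 vinylmagnesium bromide
Product: 8 (3R,3aR,6aR)-6a-ethenyl-6-methyl-4,6a-dihydrospiro[cyclopenta[b]furan-3,2'-oxiran]-2(3aH)-one, via bromomagnesium tertiary alkoxide 7 (not isolated)
Conditions: 6 (1.1 equiv), CeCl3 (1.2 equiv), THF, −78 °C → rt; aq NH4Cl
Reagents that add atoms: none
Why: Cerium-mediated Grignard 1,2-addition to the enone carbonyl occurs anti to the bulky oxiranyl substituent, so the new tertiary alkoxide (6aR) is cis to the ester and lactonises (intramolecular acyl substitution), which protects the ester as a single-addition acyl donor.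

**Step 4**
Reactants: 9 2-methylbut-3-yn-2-ol
Product: 10 (E)-2-methyl-4-(tributylstannyl)but-3-en-2-ol
Conditions: Bu3SnH (1.15 equiv), AIBN (5 mol%), neat, 85 °C
Reagents that add atoms: tributyltin hydride, CCCC[SnH](CCCC)CCCC
Why: Radical hydrostannation of the terminal alkyne with equilibration by excess stannyl radical gives the thermodynamic (E)-β-vinylstannane.

**Step 5**
Reactants: 8 (3R,3aR,6aR)-6a-ethenyl-6-methyl-4,6a-dihydrospiro[cyclopenta[b]furan-3,2'-oxiran]-2(3aH)-one; 10 (E)-2-methyl-4-(tributylstannyl)but-3-en-2-ol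
Product: 12 (2E)-1-{(2R)-2-[(1R,2R)-2-ethenyl-2-hydroxy-3-methylcyclopent-3-en-1-yl]oxiran-2-yl}-4-hydroxy-4-methylpent-2-en-1-one, via dilithiated alkenyl alkoxide 11 (not isolated)
Conditions: 10 (1.5 equiv), n-BuLi (3.0 equiv), THF, −78 → −20 °C; then 8, −78 °C, 1 h; aq NH4Cl at −78 °C
Reagents that add atoms: none
Why: Sn–Li exchange keeps the E geometry, and addition of the alkenyllithium to the γ-lactone stops at the lithium lactolate (acylation of an organolithium by a lactone), so work-up releases the enone and the free tertiary alcohol (open form, in equilibrium with its cyclic hemiketal) without touching a stereocentre.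

**Step 6**
Reactants: 12 (2E)-1-{(2R)-2-[(1R,2R)-2-ethenyl-2-hydroxy-3-methylcyclopent-3-en-1-yl]oxiran-2-yl}-4-hydroxy-4-methylpent-2-en-1-one
Product: 13 (2E)-1-{(2R)-2-[(1S,2R,3R,5S)-2-ethenyl-2-hydroxy-1-methyl-6-oxabicyclo[3.1.0]hexan-3-yl]oxiran-2-yl}-4-hydroxy-4-methylpent-2-en-1-one
Conditions: VO(acac)2 (5 mol%), t-BuOOH (1.3 equiv, decane), CH2Cl2, 0 °C → rt
Reagents that add atoms: tert-butyl hydroperoxide, CC(C)(C)OO
Why: Vanadium-catalysed hydroxyl-directed epoxidation delivers oxygen to the electron-rich trisubstituted ring alkene syn to the tertiary OH, that is on the face of the side chain, setting C3 and C4 with the cis relationship that direct enone epoxidation of the six-membered ring would not give; the vinyl group and the electron-poor enone react much more slowly.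

**Step 7**
Reactants: 13 (2E)-1-{(2R)-2-[(1S,2R,3R,5S)-2-ethenyl-2-hydroxy-1-methyl-6-oxabicyclo[3.1.0]hexan-3-yl]oxiran-2-yl}-4-hydroxy-4-methylpent-2-en-1-one
Product: 14 (1S,2R,3R,5S)-2-hydroxy-3-{(2R)-2-[(2E)-4-hydroxy-4-methylpent-2-enoyl]oxiran-2-yl}-1-methyl-6-oxabicyclo[3.1.0]hexane-2-carbaldehyde
Conditions: O3, CH2Cl2/MeOH 4:1, −78 °C, Sudan Red 7B end point; Me2S, −78 °C → rt
Reagents that add atoms: ozone, [O-][O+]=O
Why: Chemoselective ozonolysis with reductive work-up cleaves the isolated vinyl group in preference to the conjugated, sterically shielded enone C=C and gives the α-hydroxy aldehyde without affecting any stereocentre.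

**Step 8**
Reactants: 14 (1S,2R,3R,5S)-2-hydroxy-3-{(2R)-2-[(2E)-4-hydroxy-4-methylpent-2-enoyl]oxiran-2-yl}-1-methyl-6-oxabicyclo[3.1.0]hexane-2-carbaldehyde
Product: 16 (1S,3R,4R,6S)-3-hydroxy-4-{(2R)-2-[(2E)-4-hydroxy-4-methylpent-2-enoyl]oxiran-2-yl}-1-methyl-7-oxabicyclo[4.1.0]heptan-2-one, via lithium ketolate 15 (not isolated)
Conditions: LiOt-Bu (1.0 equiv), THF, −40 → 0 °C; AcOH (1.1 equiv)
Reagents that add atoms: none
Why: Alkoxide-triggered α-ketol (acyloin) rearrangement in which the lithium chelate holds C–O⁻ and C=O syn-periplanar and the electron-rich C2–C6 bond, rather than the inductively deactivated oxiranyl carbon C3, shifts suprafacially to the formyl carbon with retention at C6; this expands the cyclopentane to the cyclohexanone and creates C1 with its oxygen cis to the side chain (3R), while the ring oxirane cannot take part because it is syn to the alkoxide.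

**Step 9**
Reactants: 16 (1S,3R,4R,6S)-3-hydroxy-4-{(2R)-2-[(2E)-4-hydroxy-4-methylpent-2-enoyl]oxiran-2-yl}-1-methyl-7-oxabicyclo[4.1.0]heptan-2-one; 17 3-methylbutanoic acid
Product: 18 (1S,3S,4R,6S)-4-{(2R)-2-[(2E)-4-hydroxy-4-methylpent-2-enoyl]oxiran-2-yl}-1-methyl-2-oxo-7-oxabicyclo[4.1.0]heptan-3-yl 3-methylbutanoate
Conditions: 17 (1.5 equiv), PPh3 (1.5 equiv), DIAD (1.5 equiv), toluene, 0 °C → rt
Reagents that add atoms: none
Why: Mitsunobu esterification, in which isovalerate displaces the axial, carbonyl-activated oxyphosphonium by SN2 from the face anti to the side chain, inverts C1 (3R → 3S) to the trans ester while the tertiary alcohol is inert.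

**Compound list**
1 | 2-methylcyclopent-2-en-1-one | CC1=CCCC1=O | starting material
2 | trimethyl[(5-methylcyclopenta-1,4-dien-1-yl)oxy]silane | CC1=CCC=C1O[Si](C)(C)C | intermediate
3 | methyl 3-bromo-2-oxopropanoate (methyl bromopyruvate) | COC(=O)C(=O)CBr | starting material
4 | methyl (2S)-3-bromo-2-[(1S)-3-methyl-2-oxocyclopent-3-en-1-yl]-2-[(trimethylsilyl)oxy]propanoate | COC(=O)[C@@](CBr)(O[Si](C)(C)C)[C@@H]1CC=C(C)C1=O | intermediate
5 | methyl (2R)-2-[(1S)-3-methyl-2-oxocyclopent-3-en-1-yl]oxirane-2-carboxylate | COC(=O)[C@]1(CO1)[C@@H]1CC=C(C)C1=O | intermediate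
6 | vinylmagnesium bromide | C=C[Mg]Br | starting material
7 | bromomagnesium alkoxide of the 1,2-adduct of 5 (vinyl anti to the oxiranyl group) | C=C[C@]1(O[Mg]Br)C(C)=CC[C@H]1[C@]1(C(=O)OC)CO1 | intermediate
8 | (3R,3aR,6aR)-6a-ethenyl-6-methyl-4,6a-dihydrospiro[cyclopenta[b]furan-3,2'-oxiran]-2(3aH)-one (cis-fused spiro-epoxy γ-lactone) | C=C[C@@]12OC(=O)[C@]3(CO3)[C@@H]1CC=C2C | intermediate
9 | 2-methylbut-3-yn-2-ol | CC(C)(O)C#C | starting material
10 | (E)-2-methyl-4-(tributylstannyl)but-3-en-2-ol | CCCC[Sn](CCCC)(CCCC)/C=C/C(C)(C)O | intermediate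
11 | lithium (E)-4-lithio-2-methylbut-3-en-2-olate | [Li]/C=C/C(C)(C)O[Li] | intermediate
12 | (2E)-1-{(2R)-2-[(1R,2R)-2-ethenyl-2-hydroxy-3-methylcyclopent-3-en-1-yl]oxiran-2-yl}-4-hydroxy-4-methylpent-2-en-1-one | C=C[C@]1(O)C(C)=CC[C@H]1[C@]1(C(=O)/C=C/C(C)(C)O)CO1 | intermediate
13 | (2E)-1-{(2R)-2-[(1S,2R,3R,5S)-2-ethenyl-2-hydroxy-1-methyl-6-oxabicyclo[3.1.0]hexan-3-yl]oxiran-2-yl}-4-hydroxy-4-methylpent-2-en-1-one | C=C[C@]1(O)[C@@]2(C)O[C@H]2C[C@H]1[C@]1(C(=O)/C=C/C(C)(C)O)CO1 | intermediate
14 | (1S,2R,3R,5S)-2-hydroxy-3-{(2R)-2-[(2E)-4-hydroxy-4-methylpent-2-enoyl]oxiran-2-yl}-1-methyl-6-oxabicyclo[3.1.0]hexane-2-carbaldehyde | O=C[C@]1(O)[C@@]2(C)O[C@H]2C[C@H]1[C@]1(C(=O)/C=C/C(C)(C)O)CO1 | intermediate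
15 | lithium alkoxide of 16 | [Li]O[C@H]1C(=O)[C@@]2(C)O[C@H]2C[C@H]1[C@]1(C(=O)/C=C/C(C)(C)O)CO1 | intermediate
16 | (1S,3R,4R,6S)-3-hydroxy-4-{(2R)-2-[(2E)-4-hydroxy-4-methylpent-2-enoyl]oxiran-2-yl}-1-methyl-7-oxabicyclo[4.1.0]heptan-2-one | O[C@H]1C(=O)[C@@]2(C)O[C@H]2C[C@H]1[C@]1(C(=O)/C=C/C(C)(C)O)CO1 | intermediate
17 | 3-methylbutanoic acid | CC(C)CC(=O)O | starting material
18 | (1S,3S,4R,6S)-4-{(2R)-2-[(2E)-4-hydroxy-4-methylpent-2-enoyl]oxiran-2-yl}-1-methyl-2-oxo-7-oxabicyclo[4.1.0]heptan-3-yl 3-methylbutanoate | CC(C)CC(=O)O[C@@H]1C(=O)[C@@]2(C)O[C@H]2C[C@H]1[C@]1(C(=O)/C=C/C(C)(C)O)CO1 | target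

**Step count and risks**
Total: 9 steps. Longest linear sequence: 8 steps (1, 2, 3, 5, 6, 7, 8, 9).

The three steps most likely to fail are these.

Step 2, the proposed new aldol/Darzens annulation. It could fail through a hetero-Diels–Alder reaction of the cyclopentadiene unit, low syn selectivity, or retro-aldol before ring closure. The fallback uses known auxiliary-controlled chemistry, sets out from 2 and comes back at 8. Bromopyruvoyl chloride (from bromopyruvic acid and Cl2CHOMe) is esterified with (−)-8-phenylmenthol to give (1R,2S,5R)-8-phenylmenthyl bromopyruvate F1. A SnCl4-mediated Mukaiyama aldol of 2 with F1 (CH2Cl2, −78 °C), in which the phenyl ring shields one face of the chelated keto ester, gives the 8-phenylmenthyl bromohydrin ester F2. K2CO3 in MeOH at 0 °C closes it to the 8-phenylmenthyl glycidate F3. F3 then takes the place of 5 under the conditions of step 3, where lactonisation expels the auxiliary alcohol and gives 8.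

Step 7, ozonolysis of the vinyl group beside the side-chain enone. The risk is over-oxidation of the enone C=C. The fallback sets out from 5 and comes back at 14, and uses a dithiane as the formyl equivalent so that no oxidative cleavage is needed. 2-Lithio-1,3-dithiane adds to 5 (THF, −78 °C → rt) and the alkoxide lactonises as in step 3 to give the dithianyl spiro-lactone F4. Opening with 11 as in step 5 gives the dithianyl hydroxy enone F5. MeI/CaCO3 in aqueous MeCN unmasks the ring-alkene hydroxy aldehyde F6. VO(acac)2/t-BuOOH then epoxidises the ring alkene syn to the tertiary OH and gives 14.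

Step 8, the ring expansion. The main risk is migration of the oxiranyl carbon C3 instead of C6, which I could not settle from precedent; equilibration of the ketolate through the enediolate is the second risk. If the trans ketol forms instead, it is simply acylated with retention. The fallback sets out from 14 and comes back at 16, and changes from the anionic push to an electrophilic pull, which penalises migration of the electron-poor oxiranyl carbon more strongly. Silylation of 14 (TMSOTf, 2,6-lutidine, CH2Cl2, −78 °C) gives the bis(trimethylsilyl) ether of 14 F7. A bulky aluminium Lewis acid (Me3Al or MABR type, toluene, −78 °C) promotes the known 1,2-shift of α-siloxy aldehydes to α-siloxy ketones and gives the bis(trimethylsilyl) ether of 16 F8. Citric acid in MeOH removes both silyl groups and returns 16.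

**Further compounds**
F1 | step 2 | (1R,2S,5R)-5-methyl-2-(2-phenylpropan-2-yl)cyclohexyl 3-bromo-2-oxopropanoate | CC(C)(c1ccccc1)[C@@H]1CC[C@@H](C)C[C@H]1OC(=O)C(=O)CBr
F2 | step 2 | (1R,2S,5R)-5-methyl-2-(2-phenylpropan-2-yl)cyclohexyl (2S)-3-bromo-2-hydroxy-2-[(1S)-3-methyl-2-oxocyclopent-3-en-1-yl]propanoate | CC(C)(c1ccccc1)[C@@H]1CC[C@@H](C)C[C@H]1OC(=O)[C@@](CBr)(O)[C@@H]1CC=C(C)C1=O
F3 | step 2 | (1R,2S,5R)-5-methyl-2-(2-phenylpropan-2-yl)cyclohexyl (2R)-2-[(1S)-3-methyl-2-oxocyclopent-3-en-1-yl]oxirane-2-carboxylate | CC(C)(c1ccccc1)[C@@H]1CC[C@@H](C)C[C@H]1OC(=O)[C@]1(CO1)[C@@H]1CC=C(C)C1=O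
F4 | step 7 | 6a-(1,3-dithian-2-yl) analogue of lactone 8 (same configuration; dithianyl in place of ethenyl) | S1CCCSC1[C@@]12OC(=O)[C@]3(CO3)[C@@H]1CC=C2C
F5 | step 7 | 2-(1,3-dithian-2-yl) analogue of 12 (dithianyl in place of ethenyl) | S1CCCSC1[C@]1(O)C(C)=CC[C@H]1[C@]1(C(=O)/C=C/C(C)(C)O)CO1
F6 | step 7 | (1R,5R)-1-hydroxy-5-{(2R)-2-[(2E)-4-hydroxy-4-methylpent-2-enoyl]oxiran-2-yl}-2-methylcyclopent-2-ene-1-carbaldehyde | O=C[C@]1(O)C(C)=CC[C@H]1[C@]1(C(=O)/C=C/C(C)(C)O)CO1
F7 | step 8 | bis(trimethylsilyl) ether of 14 (both hydroxyls silylated) | O=C[C@]1(O[Si](C)(C)C)[C@@]2(C)O[C@H]2C[C@H]1[C@]1(C(=O)/C=C/C(C)(C)O[Si](C)(C)C)CO1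
F8 | step 8 | bis(trimethylsilyl) ether of 16 (both hydroxyls silylated) | C[Si](C)(C)O[C@H]1C(=O)[C@@]2(C)O[C@H]2C[C@H]1[C@]1(C(=O)/C=C/C(C)(C)O[Si](C)(C)C)CO1
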